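**Plan**
- The arene of docosyl 2,3-dihydroxybenzoate is read as a cyclohexane-1,2-dione β-keto ester two hydrogens below the aromatic level: ring carbon C-1 is the carbon α to the docosyl ester, and C-2 and C-3 are the adjacent oxygen-bearing carbons.
- Cuts, in retrosynthetic order: the C-4 to C-6 unsaturation (dehydrogenation), the C-3 carbonyl (back to a 1,3-dithiane), ring bond C-1–C-2 (Claisen/Dieckmann), chain bond C-3–C-4 (dithiane alkylation), and the ester C–O bond to docosanol.
- Forward: 5-bromopentanoic acid is esterified with docosanol, the bromide alkylates ethyl 1,3-dithiane-2-carboxylate (C-3–C-4), and the only ring closes by attack of C-1 on the ethyl ester carbonyl C-2; C-3 is then unmasked and the ring aromatised.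
- The dithiane carbon has no α-hydrogen, so only C-1 can become the nucleophile, and the ethyl ester is the only electrophile within six-ring reach.
- Stereochemistry: the target is achiral and has no stereocentre, so nothing needs to be controlled; the transient C-1 iodide is racemic and its centre disappears on aromatisation.

Key step: step 3

Remark: compounds 9 and 10 are written as their hydrogen-bonded enol tautomers, which are expected to predominate; ring numbering C-1 to C-6 is that of the benzoate ring of the target throughout.

**Route**

Step 1
Reactants: 1 5-bromopentanoic acid; 2 docosan-1-ol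
Product: 3 docosyl 5-bromopentanoate
Conditions: p-toluenesulfonic acid monohydrate (5 mol%), toluene, reflux, Dean–Stark trap
Reagents that add atoms: none
Why: Fischer esterification driven to completion by azeotropic removal of water should join the equimolar acid and alcohol, and the primary bromide is inert to the acid catalyst.

Step 2
Reactants: 4 ethyl 1,3-dithiane-2-carboxylate; 3 docosyl 5-bromopentanoate
Product: 6 docosyl 5-[2-(ethoxycarbonyl)-1,3-dithian-2-yl]pentanoate, via sodium dithianyl ester enolate 5 (not isolated)
Conditions: NaH (1.05 equiv), DMF/toluene 1:1, 0 °C; then 3, 0 °C to rt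
Reagents that add atoms: none
Why: The sulfur- and ester-stabilised carbanion of 4 is a soft nucleophile that should undergo clean SN2 alkylation with the primary bromide (Corey–Seebach-type alkylation of a 2-carboalkoxy-1,3-dithiane), forming C-3–C-4 while the far less acidic docosyl ester stays untouched.

Step 3
Reactants: 6 docosyl 5-[2-(ethoxycarbonyl)-1,3-dithian-2-yl]pentanoate
Product: 9 docosyl 7-hydroxy-1,5-dithiaspiro[5.5]undec-7-ene-8-carboxylate (enol form of the β-keto ester), via acyclic lithium ester enolate 7 (not isolated), via cyclic lithium keto ester enolate 8 (not isolated)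
Conditions: LiN(SiMe3)2 (2.5 equiv), THF (0.02 M final), slow addition of 6 at −40 °C, then 0 °C; 1 M HCl quench
Reagents that add atoms: none
Why: LiN(SiMe3)2 removes a proton from the only enolisable position, the CH2 α to the docosyl ester (C-1), and the resulting enolate 7 adds to the ethyl ester carbonyl (C-2) carried by the dithiane carbon (C-3); the tetrahedral intermediate expels ethoxide and the second equivalent of base converts the β-keto ester at once into its chelated enolate 8, which acid work-up protonates to 9. The closest known reaction type is the Dieckmann condensation, here in its crossed form onto a non-enolisable ester. The single new ring, the six-membered carbocycle, closes in a 6-(enolexo)-exo-trig mode with formation of the C-1–C-2 bond. No stereocentre is created, since C-1 ends as an enol carbon and C-3 carries two identical sulfur arms. The step needs chemoselectivity between the two esters and ring closure in preference to intermolecular condensation or ethoxide exchange at the docosyl ester. The first is fixed by the substrate, because the dithiane carbon has no hydrogen and the ethyl ester is the only carbonyl within six-ring reach of C-1; the second is secured by slow addition into excess base at high dilution, which leaves almost no free ester for lithium ethoxide to attack, and by the irreversible final deprotonation.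

Step 4
Reactants: 9 docosyl 7-hydroxy-1,5-dithiaspiro[5.5]undec-7-ene-8-carboxylate
Product: 10 docosyl 2-hydroxy-3-oxocyclohex-1-ene-1-carboxylate (enol form of docosyl 2,3-dioxocyclohexane-1-carboxylate)
Conditions: Hg(ClO4)2·3H2O (2.2 equiv), CaCO3 (4 equiv), THF/H2O 5:1, 0 °C to rt; filtration, aq. NH4Cl wash
Reagents that add atoms: water, O
Why: Thiophilic divalent mercury binds both sulfur atoms and turns the dithioacetal into a leaving group so that water adds at C-3 (mercury-assisted dithioacetal hydrolysis, the unmasking half of Corey–Seebach umpolung), and unlike N-halosuccinimide reagents it should not halogenate the enolised β-keto ester, while CaCO3 takes up the HClO4 released.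

Step 5
Reactants: 10 docosyl 2-hydroxy-3-oxocyclohex-1-ene-1-carboxylate
Product: 12 Gentiside J (docosyl 2,3-dihydroxybenzoate), via tertiary C-1 iodide 11 (not isolated)
Conditions: I2 (20 mol%), DMSO, 80 °C, argon; aq. Na2S2O3 work-up
Reagents that add atoms: none
Why: This is the iodine-catalysed dehydrogenation with DMSO as terminal oxidant that is known to turn cyclohexane-1,2-diones and cyclohexenones into catechols and phenols: the enol is iodinated at C-1, HI is lost across C-1/C-6, the ene-dione tautomerises to the aromatic catechol, and DMSO reoxidises HI to I2 so that no stoichiometric halogen meets the product.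

**Compound list**

1 | 5-bromopentanoic acid | OC(=O)CCCCBr | starting material
2 | docosan-1-ol | CCCCCCCCCCCCCCCCCCCCCCO | starting material
3 | docosyl 5-bromopentanoate | CCCCCCCCCCCCCCCCCCCCCCOC(=O)CCCCBr | intermediate
4 | ethyl 1,3-dithiane-2-carboxylate | CCOC(=O)C1SCCCS1 | starting material
5 | sodium enolate of ethyl 1,3-dithiane-2-carboxylate (not isolated) | CCOC([O-])=C1SCCCS1.[Na+] | intermediate
6 | docosyl 5-[2-(ethoxycarbonyl)-1,3-dithian-2-yl]pentanoate | CCCCCCCCCCCCCCCCCCCCCCOC(=O)CCCCC1(C(=O)OCC)SCCCS1 | intermediate
7 | lithium enolate of the docosyl ester of 6 (not isolated) | CCCCCCCCCCCCCCCCCCCCCCOC([O-])=CCCCC1(C(=O)OCC)SCCCS1.[Li+] | intermediate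
8 | lithium 8-(docosyloxycarbonyl)-1,5-dithiaspiro[5.5]undec-7-en-7-olate (not isolated) | CCCCCCCCCCCCCCCCCCCCCCOC(=O)C1=C([O-])C2(CCC1)SCCCS2.[Li+] | intermediate
9 | docosyl 7-hydroxy-1,5-dithiaspiro[5.5]undec-7-ene-8-carboxylate | CCCCCCCCCCCCCCCCCCCCCCOC(=O)C1=C(O)C2(CCC1)SCCCS2 | intermediate
10 | docosyl 2-hydroxy-3-oxocyclohex-1-ene-1-carboxylate | CCCCCCCCCCCCCCCCCCCCCCOC(=O)C1=C(O)C(=O)CCC1 | intermediate
11 | docosyl 1-iodo-2,3-dioxocyclohexane-1-carboxylate (racemic, not isolated) | CCCCCCCCCCCCCCCCCCCCCCOC(=O)C1(I)CCCC(=O)C1=O | intermediate
12 | Gentiside J, docosyl 2,3-dihydroxybenzoate | CCCCCCCCCCCCCCCCCCCCCCOC(=O)c1cccc(O)c1O | target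

**Count**

Total steps: 5. Longest linear sequence: 5 steps (from 1 or 2 to 12).

**Steps most likely to fail**

Step 3 (ring closure). The lithium ethoxide set free may exchange with the docosyl ester, and intermolecular Claisen condensation may compete with cyclisation, so that mixed esters and oligomers form. The fallback closes the ring on a diester whose two alkoxy groups are the same and installs the docosyl group afterwards; it sets out from 1 and 4 and comes back at 9. Acid 1 is esterified with ethanol (H2SO4 cat., reflux) to ethyl 5-bromopentanoate F1. F1 alkylates the sodium enolate 5 made from 4 with NaH to give ethyl 5-[2-(ethoxycarbonyl)-1,3-dithian-2-yl]pentanoate F2. NaOEt in toluene at 80 °C, where alkoxide exchange is degenerate, closes the ring to sodium 8-(ethoxycarbonyl)-1,5-dithiaspiro[5.5]undec-7-en-7-olate F3 (not isolated), and acidification gives ethyl 7-hydroxy-1,5-dithiaspiro[5.5]undec-7-ene-8-carboxylate F4. Heating F4 with docosan-1-ol 2 and catalytic 4-(dimethylamino)pyridine in toluene, with distillation of ethanol (β-keto ester transesterification through the acylketene), should give 9.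

Step 4 (unmasking of C-3). Ionisation of the C–S bond next to the enolised carbonyl may be slow, so that hydrolysis stalls, or the mercury salt may attack the enol carbon instead of sulfur. The fallback activates sulfur by oxidation and hydrolyses without a heavy metal; it sets out from 9 and comes back at 10. NaIO4 (1.05 equiv) in aqueous methanol/THF at 0 °C oxidises one sulfur to docosyl 7-hydroxy-1,5-dithiaspiro[5.5]undec-7-ene-8-carboxylate 1-oxide F5 (racemic mixture of diastereomers at sulfur). Its protonated sulfinyl group is a much better leaving group, so aqueous HClO4 in THF at room temperature should hydrolyse it to 10 with release of 1,2-dithiolane.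

Step 5 (aromatisation). The freshly formed catechol may be iodinated or oxidised further while oxidant is still present, or dehydrogenation may stop short. The fallback separates halogenation from elimination so that the catechol never meets an oxidant; it sets out from 10 and comes back at 12. N-bromosuccinimide (1.0 equiv) in CH2Cl2 at 0 °C brominates the enol carbon C-1 to racemic docosyl 1-bromo-2,3-dioxocyclohexane-1-carboxylate F6, which is isolated free of oxidant. Li2CO3 and LiBr in DMF at 100 °C under argon then remove HBr across C-1/C-6, and the ene-dione tautomerises to 12 (the bromination–dehydrobromination used to aromatise 2,3-dioxocyclohexane carboxylates).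

**Further compounds**

F1 | step 3 | ethyl 5-bromopentanoate | CCOC(=O)CCCCBr
F2 | step 3 | ethyl 5-[2-(ethoxycarbonyl)-1,3-dithian-2-yl]pentanoate | CCOC(=O)CCCCC1(C(=O)OCC)SCCCS1
F3 | step 3 | sodium 8-(ethoxycarbonyl)-1,5-dithiaspiro[5.5]undec-7-en-7-olate | CCOC(=O)C1=C([O-])C2(CCC1)SCCCS2.[Na+]
F4 | step 3 | ethyl 7-hydroxy-1,5-dithiaspiro[5.5]undec-7-ene-8-carboxylate | CCOC(=O)C1=C(O)C2(CCC1)SCCCS2
F5 | step 4 | docosyl 7-hydroxy-1,5-dithiaspiro[5.5]undec-7-ene-8-carboxylate 1-oxide (racemic, mixture of diastereomers at sulfur) | CCCCCCCCCCCCCCCCCCCCCCOC(=O)C1=C(O)C2(CCC1)SCCCS2=O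
F6 | step 5 | docosyl 1-bromo-2,3-dioxocyclohexane-1-carboxylate (racemic) | CCCCCCCCCCCCCCCCCCCCCCOC(=O)C1(Br)CCCC(=O)C1=O
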